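**Plan**

- The target is a (2R)-flavanone whose ring A is pentasubstituted in the order C4a (acyl carbon), C5 (OH), C6 (2-hydroxybenzyl), C7 (OMe), C8 (H), C8a (O1). This is the pattern laid down when a vinylketene combines with a 1-silyloxyalkyne.
- Retrosynthesis: after exchanging the free OH and OMe groups for O-benzyl and O-silyl, ring A is cut at C5–C6, C7–C8 and C4a–C5 (C8–C8a is traced to a Wolff shift). This gives an (R)-2-aryl-6-(diazoacetyl)-2,3-dihydro-4H-pyran-4-one and an arylmethyl siloxyalkyne.
- The diazoketone is cut at its diazomethyl–carbonyl bond to a pyranone-6-carboxylate. Ring C is cut at O1–C8a and C2–C3 to 4-(benzyloxy)benzaldehyde and the bis-silyl dienol ether of methyl 2,4-dioxopentanoate. The alkyne is cut at the triple bond to methyl [2-(benzyloxy)phenyl]acetate and one carbon from CH2Br2.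
- Forward order: ring C by a formal hetero-Diels–Alder reaction, then ester to acid to diazoketone. In parallel, phenol benzylation and ester to siloxyalkyne. Then ring A by photochemical benzannulation, and last desilylation, O-methylation at C7 and hydrogenolysis.
- Stereochemistry: the only stereocentre, C2 (R), is set by a Ti(OiPr)4/(R)-BINOL catalyst in the aldol stage of the hetero-Diels–Alder step. All later steps are non-basic so that ring C cannot open by retro-oxa-Michael reaction.

Key step: step 7

Remark: Re-face attack on the aryl aldehyde is assumed for the Ti(OiPr)4/(R)-BINOL catalyst with the silyloxydiene, as with related silyl nucleophiles. If the opposite sense is found, (S)-BINOL is used and nothing else changes.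

**Route**

Step 1
Reactants: 1 methyl 2,4-dioxopentanoate
Product: 2 methyl (2Z)-2,4-bis(trimethylsilyloxy)penta-2,4-dienoate
Conditions: Me3SiOTf (2.2 equiv), Et3N, Et2O, 0 °C to rt; used crude
Reagents that add atoms: trimethylsilyl trifluoromethanesulfonate, C[Si](C)(C)OS(=O)(=O)C(F)(F)F
Why: Double O-silylation (silyl enol ether formation) of a 1,3-dicarbonyl unit with Me3SiOTf and Et3N is the standard entry to 1,3-bis(silyloxy)-1,3-dienes, the chelated C2 enol being silylated first and the methyl ketone then enolised at its CH3 group.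

Step 2
Reactants: 2 methyl (2Z)-2,4-bis(trimethylsilyloxy)penta-2,4-dienoate; 3 4-(benzyloxy)benzaldehyde
Product: 5 methyl (2R)-2-[4-(benzyloxy)phenyl]-4-oxo-3,4-dihydro-2H-pyran-6-carboxylate, via aldol adduct 4 (not isolated)
Conditions: Ti(OiPr)4 (10 mol %), (R)-BINOL (20 mol %), 4 Å MS, Et2O, −20 °C; then TFA, CH2Cl2, 0 °C, brief
Reagents that add atoms: none
Why: A vinylogous Mukaiyama aldol addition of the terminal CH2 of the diene to the titanium-bound aldehyde (a formal hetero-Diels–Alder reaction) should occur on the Re face exposed by the (R)-BINOL ligand and so set the (R) carbinol centre, after which acid removes the silyl groups, the new hydroxyl forms a hemiketal with the C2 keto group and water is lost to give the dihydropyranone.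

Step 3
Reactants: 5 methyl (2R)-2-[4-(benzyloxy)phenyl]-4-oxo-3,4-dihydro-2H-pyran-6-carboxylate
Product: 6 (2R)-2-[4-(benzyloxy)phenyl]-4-oxo-3,4-dihydro-2H-pyran-6-carboxylic acid
Conditions: Me3SnOH, ClCH2CH2Cl, 80 °C; then dilute HCl wash
Reagents that add atoms: trimethyltin hydroxide, C[Sn](C)(C)O
Why: Ester hydrolysis with Me3SnOH is a tin-assisted acyl substitution under near-neutral conditions, so the C3 protons, whose removal would open the ring by retro-oxa-Michael reaction and erode the C2 centre, should stay in place, as should the enone and the benzyl ether.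

Step 4
Reactants: 6 (2R)-2-[4-(benzyloxy)phenyl]-4-oxo-3,4-dihydro-2H-pyran-6-carboxylic acid
Product: 8 (2R)-2-[4-(benzyloxy)phenyl]-6-(2-diazoacetyl)-2,3-dihydro-4H-pyran-4-one, via acid chloride 7 (not isolated)
Conditions: Me2C=C(Cl)NMe2, CH2Cl2, 0 °C; then CH2N2 (3 equiv), Et2O, 0 °C
Reagents that add atoms: diazomethane, C=[N+]=[N-]
Why: Acylation of diazomethane by an acid chloride (the first stage of the Arndt–Eistert sequence) is known for chromone-2-carbonyl chlorides and should outrun dipolar addition to the β-oxygenated enone, the chloride being made without acid by the α-chloroenamine and the HCl being taken up by a second equivalent of CH2N2.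

Step 5
Reactants: 9 methyl (2-hydroxyphenyl)acetate
Product: 10 methyl [2-(benzyloxy)phenyl]acetate
Conditions: BnBr, K2CO3, acetone, reflux
Reagents that add atoms: benzyl bromide, BrCc1ccccc1
Why: Williamson ether synthesis on the phenol is routine and installs a group that withstands organolithium bases, light and fluoride and is removed in the last hydrogenolysis.

Step 6
Reactants: 10 methyl [2-(benzyloxy)phenyl]acetate
Product: 13 ({3-[2-(benzyloxy)phenyl]prop-1-yn-1-yl}oxy)tri(propan-2-yl)silane, via lithium dibromoenolate 11 (not isolated), via lithium ynolate 12 (not isolated)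
Conditions: CH2Br2, lithium 2,2,6,6-tetramethylpiperidide (2 equiv), THF, −78 °C; n-BuLi, −78 °C to rt; then (i-Pr)3SiCl, −78 °C to rt
Reagents that add atoms: dibromomethane, BrCBr; chlorotri(propan-2-yl)silane, CC(C)[Si](Cl)(C(C)C)C(C)C
Why: In the Kowalski ester homologation LiCHBr2 adds to the ester, the derived dibromoketone enolate undergoes bromine–lithium exchange and 1,2-shift of the arylmethyl group to the lithium ynolate, and the bulky silyl chloride traps this anion on oxygen to give the siloxyalkyne.

Step 7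
Reactants: 8 (2R)-2-[4-(benzyloxy)phenyl]-6-(2-diazoacetyl)-2,3-dihydro-4H-pyran-4-one; 13 ({3-[2-(benzyloxy)phenyl]prop-1-yn-1-yl}oxy)tri(propan-2-yl)silane
Product: 17 (2R)-6-[2-(benzyloxy)benzyl]-2-[4-(benzyloxy)phenyl]-5-hydroxy-7-[tri(propan-2-yl)silyloxy]-2,3-dihydro-4H-chromen-4-one, via vinylketene 14 (not isolated), via vinylcyclobutenone 15 (not isolated), via dienylketene 16 (not isolated)
Conditions: hν (ca. 350 nm, Pyrex), degassed ClCH2CH2Cl, rt; then 80 °C
Reagents that add atoms: none
Why: Light expels N2 from 8 and the Wolff 1,2-shift of pyranone carbon C6 gives vinylketene 14, whose ketene C=C bond adds [2+2] to the electron-rich triple bond of 13 to close the four-membered ring of 15 by a polar cycloaddition; warming opens 15 by 4π conrotatory electrocyclic ring opening to dienylketene 16, which closes ring A by 6π disrotatory electrocyclisation between the ketene carbon and pyranone C5 (the future C4a) and then tautomerises to the phenol. The closest known reaction is the Danheiser benzannulation in its diazoketone variant with siloxyalkynes, which turns α,β-unsaturated diazomethyl ketones into resorcinol monosilyl ethers. In flavanone numbering the cascade forms C5–C6, C7–C8 and C4a–C5, and the Wolff shift forms C8–C8a. No stereocentre is created in the product: the ring carbon of 15 that carries the pyranone is a transient centre lost on ring opening, and C2 lies outside the reacting π system and is untouched under these neutral conditions. The selectivity needed is regiochemical and is fixed by polarity, the nucleophilic alkyne carbon bearing the arylmethyl group bonding to the electrophilic ketene carbonyl carbon, so that the benzyl group ends at C6 next to the new C5 hydroxyl and the silyloxy group at C7. The Pyrex filter keeps the benzyl aryl ethers from absorbing, and the hydrogen bond from the C5 hydroxyl to the C4 carbonyl should protect the product from acylation by remaining ketene.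

Step 8
Reactants: 17 (2R)-6-[2-(benzyloxy)benzyl]-2-[4-(benzyloxy)phenyl]-5-hydroxy-7-[tri(propan-2-yl)silyloxy]-2,3-dihydro-4H-chromen-4-one
Product: 18 (2R)-6-[2-(benzyloxy)benzyl]-2-[4-(benzyloxy)phenyl]-5,7-dihydroxy-2,3-dihydro-4H-chromen-4-one
Conditions: Bu4NF, AcOH (1:1), THF, 0 °C
Reagents that add atoms: none
Why: Fluoride-mediated desilylation of an aryl silyl ether is fast, and the acetic acid buffer keeps the medium non-basic so that the flavanone is not opened to the chalcone and C2 is not epimerised.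

Step 9
Reactants: 18 (2R)-6-[2-(benzyloxy)benzyl]-2-[4-(benzyloxy)phenyl]-5,7-dihydroxy-2,3-dihydro-4H-chromen-4-one
Product: 19 (2R)-6-[2-(benzyloxy)benzyl]-2-[4-(benzyloxy)phenyl]-5-hydroxy-7-methoxy-2,3-dihydro-4H-chromen-4-one
Conditions: Me3SiCHN2, i-Pr2NEt, MeOH/MeCN, 0 °C to rt
Reagents that add atoms: trimethylsilyldiazomethane, C[Si](C)(C)C=[N+]=[N-]
Why: O-Methylation of phenols with trimethylsilyldiazomethane in methanol should touch only the free, acidic C7 hydroxyl, because the C5 hydroxyl is held in a strong hydrogen bond to the C4 carbonyl and is known to resist diazoalkanes.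

Step 10
Reactants: 19 (2R)-6-[2-(benzyloxy)benzyl]-2-[4-(benzyloxy)phenyl]-5-hydroxy-7-methoxy-2,3-dihydro-4H-chromen-4-one
Product: 20 (+)-methylphelligrin A, (2R)-5-hydroxy-6-(2-hydroxybenzyl)-2-(4-hydroxyphenyl)-7-methoxy-2,3-dihydro-4H-chromen-4-one
Conditions: H2 (1 atm), 10% Pd/C, EtOAc, rt, stopped at full conversion
Reagents that add atoms: none
Why: Catalytic hydrogenolysis over Pd/C cleaves both benzyl ethers under neutral conditions, while the ketone, the diarylmethane and, at short reaction time in ethyl acetate, the benzylic C2–O1 bond should persist, so the (R) centre is kept.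

**Compound list**

1 | methyl 2,4-dioxopentanoate | COC(=O)C(=O)CC(C)=O | starting material
2 | methyl (2Z)-2,4-bis(trimethylsilyloxy)penta-2,4-dienoate | COC(=O)/C(O[Si](C)(C)C)=C/C(=C)O[Si](C)(C)C | intermediate
3 | 4-(benzyloxy)benzaldehyde | O=Cc1ccc(OCc2ccccc2)cc1 | starting material
4 | methyl (5R)-5-[4-(benzyloxy)phenyl]-5-hydroxy-2,4-dioxopentanoate (aldol adduct after loss of the silyl groups) | COC(=O)C(=O)CC(=O)C[C@@H](O)c1ccc(OCc2ccccc2)cc1 | intermediate
5 | methyl (2R)-2-[4-(benzyloxy)phenyl]-4-oxo-3,4-dihydro-2H-pyran-6-carboxylate | COC(=O)C1=CC(=O)C[C@H](c2ccc(OCc3ccccc3)cc2)O1 | intermediate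
6 | (2R)-2-[4-(benzyloxy)phenyl]-4-oxo-3,4-dihydro-2H-pyran-6-carboxylic acid | OC(=O)C1=CC(=O)C[C@H](c2ccc(OCc3ccccc3)cc2)O1 | intermediate
7 | (2R)-2-[4-(benzyloxy)phenyl]-4-oxo-3,4-dihydro-2H-pyran-6-carbonyl chloride | ClC(=O)C1=CC(=O)C[C@H](c2ccc(OCc3ccccc3)cc2)O1 | intermediate
8 | (2R)-2-[4-(benzyloxy)phenyl]-6-(2-diazoacetyl)-2,3-dihydro-4H-pyran-4-one | [N-]=[N+]=CC(=O)C1=CC(=O)C[C@H](c2ccc(OCc3ccccc3)cc2)O1 | intermediate
9 | methyl (2-hydroxyphenyl)acetate | COC(=O)Cc1ccccc1O | starting material
10 | methyl [2-(benzyloxy)phenyl]acetate | COC(=O)Cc1ccccc1OCc1ccccc1 | intermediate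
11 | lithium 3-[2-(benzyloxy)phenyl]-1,1-dibromoprop-1-en-2-olate | [Li+].[O-]C(Cc1ccccc1OCc1ccccc1)=C(Br)Br | intermediate
12 | lithium 3-[2-(benzyloxy)phenyl]prop-1-yn-1-olate | [Li+].[O-]C#CCc1ccccc1OCc1ccccc1 | intermediate
13 | ({3-[2-(benzyloxy)phenyl]prop-1-yn-1-yl}oxy)tri(propan-2-yl)silane | CC(C)[Si](OC#CCc1ccccc1OCc1ccccc1)(C(C)C)C(C)C | intermediate
14 | (2R)-2-[4-(benzyloxy)phenyl]-6-(2-oxoethenyl)-2,3-dihydro-4H-pyran-4-one (vinylketene) | O=C=CC1=CC(=O)C[C@H](c2ccc(OCc3ccccc3)cc2)O1 | intermediate
15 | (2R)-6-{3-[2-(benzyloxy)benzyl]-4-oxo-2-[tri(propan-2-yl)silyloxy]cyclobut-2-en-1-yl}-2-[4-(benzyloxy)phenyl]-2,3-dihydro-4H-pyran-4-one (both epimers at the cyclobutenone carbon) | O=C1C(Cc2ccccc2OCc2ccccc2)=C(O[Si](C(C)C)(C(C)C)C(C)C)C1C1=CC(=O)C[C@H](c2ccc(OCc3ccccc3)cc2)O1 | intermediate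
16 | (2R)-6-{(1E)-3-[2-(benzyloxy)benzyl]-4-oxo-2-[tri(propan-2-yl)silyloxy]buta-1,3-dien-1-yl}-2-[4-(benzyloxy)phenyl]-2,3-dihydro-4H-pyran-4-one (dienylketene) | O=C=C(Cc1ccccc1OCc1ccccc1)/C(O[Si](C(C)C)(C(C)C)C(C)C)=C\C1=CC(=O)C[C@H](c2ccc(OCc3ccccc3)cc2)O1 | intermediate
17 | (2R)-6-[2-(benzyloxy)benzyl]-2-[4-(benzyloxy)phenyl]-5-hydroxy-7-[tri(propan-2-yl)silyloxy]-2,3-dihydro-4H-chromen-4-one | CC(C)[Si](Oc1cc2c(c(O)c1Cc1ccccc1OCc1ccccc1)C(=O)C[C@H](c1ccc(OCc3ccccc3)cc1)O2)(C(C)C)C(C)C | intermediate
18 | (2R)-6-[2-(benzyloxy)benzyl]-2-[4-(benzyloxy)phenyl]-5,7-dihydroxy-2,3-dihydro-4H-chromen-4-one | Oc1cc2c(c(O)c1Cc1ccccc1OCc1ccccc1)C(=O)C[C@H](c1ccc(OCc3ccccc3)cc1)O2 | intermediate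
19 | (2R)-6-[2-(benzyloxy)benzyl]-2-[4-(benzyloxy)phenyl]-5-hydroxy-7-methoxy-2,3-dihydro-4H-chromen-4-one | COc1cc2c(c(O)c1Cc1ccccc1OCc1ccccc1)C(=O)C[C@H](c1ccc(OCc3ccccc3)cc1)O2 | intermediate
20 | (+)-methylphelligrin A, (2R)-5-hydroxy-6-(2-hydroxybenzyl)-2-(4-hydroxyphenyl)-7-methoxy-2,3-dihydro-4H-chromen-4-one | COc1cc2c(c(O)c1Cc1ccccc1O)C(=O)C[C@H](c1ccc(O)cc1)O2 | target

**Step count**

Total steps: 10.
Longest linear sequence: 8 steps (steps 1, 2, 3, 4, 7, 8, 9, 10, from methyl 2,4-dioxopentanoate).

**Steps most likely to fail**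

Step 7. Light absorbed by the enone of ring C or by the aryl ethers may divert the excited state into photocycloaddition or fragmentation, and the electron-poor vinylketene may dimerise before the alkyne captures it. The fallback generates the same ketene in the dark by dehydrochlorination. It sets out from 8: Wolff rearrangement with catalytic AgO2CPh and Et3N in aqueous THF in the dark (Arndt–Eistert homologation) should give {(2R)-2-[4-(benzyloxy)phenyl]-4-oxo-3,4-dihydro-2H-pyran-6-yl}acetic acid F1. The α-chloroenamine Me2C=C(Cl)NMe2 converts this into {(2R)-2-[4-(benzyloxy)phenyl]-4-oxo-3,4-dihydro-2H-pyran-6-yl}acetyl chloride F2. Slow addition of this chloride to Et3N and 13 in toluene at 80 °C should produce vinylketene 14 by 1,2-elimination of HCl, and from there cyclobutenone 15 and dienylketene 16 lead back to 17.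

Step 2. The titanium–BINOL complex may discriminate poorly between the aldehyde faces with this ester-bearing diene, the diene may react through its internal carbon, and the p-alkoxybenzylic carbinol may ionise during the acid cyclisation. The fallback moves stereocontrol to a stoichiometric chiral reagent and builds the diketo ester by Claisen condensation. It sets out from 3: Brown methallylation with the borane made from (+)-B-methoxydiisopinocampheylborane and methallylmagnesium chloride (Et2O, −78 °C, then NaOH/H2O2), expected to add to the Re face, should give (1R)-1-[4-(benzyloxy)phenyl]-3-methylbut-3-en-1-ol F3. Silylation with t-BuMe2SiCl and imidazole gives {[(1R)-1-[4-(benzyloxy)phenyl]-3-methylbut-3-en-1-yl]oxy}(tert-butyl)dimethylsilane F4. Lemieux–Johnson cleavage (catalytic K2OsO4·2H2O, NaIO4, 2,6-lutidine, aqueous dioxane) gives (4R)-4-[4-(benzyloxy)phenyl]-4-[(tert-butyldimethylsilyl)oxy]butan-2-one F5. Kinetic enolisation at the methyl group with LiN(SiMe3)2 at −78 °C and Claisen condensation with dimethyl oxalate gives methyl (5R)-5-[4-(benzyloxy)phenyl]-5-[(tert-butyldimethylsilyl)oxy]-2,4-dioxopentanoate F6. Desilylation with HF·pyridine releases 4, which should close and dehydrate (a trace of acid if needed) to 5.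

Step 6. LiCHBr2 or the amide base may deprotonate the acidic arylacetate α-position instead of adding to the ester carbonyl, and excess alkyllithium may metalate the benzyl ether and cause its rearrangement. The fallback reaches the ynolate by oxidation of an acetylide instead of by carbenoid rearrangement. It sets out from 10: reduction with i-Bu2AlH in CH2Cl2 at −78 °C should give [2-(benzyloxy)phenyl]acetaldehyde F7. Ohira–Bestmann homologation (dimethyl (1-diazo-2-oxopropyl)phosphonate, K2CO3, MeOH, 0 °C) gives 1-(benzyloxy)-2-(prop-2-yn-1-yl)benzene F8. One equivalent of n-BuLi in THF at −78 °C gives lithium 3-[2-(benzyloxy)phenyl]prop-1-yn-1-ide F9. Oxidation of this acetylide with LiOO-t-Bu (from t-BuOOH and LiN(SiMe3)2) gives ynolate 12, and (i-Pr)3SiOSO2CF3 silylates it on oxygen to return to 13.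

**Further compounds**

F1 | step 7 | {(2R)-2-[4-(benzyloxy)phenyl]-4-oxo-3,4-dihydro-2H-pyran-6-yl}acetic acid | OC(=O)CC1=CC(=O)C[C@H](c2ccc(OCc3ccccc3)cc2)O1
F2 | step 7 | {(2R)-2-[4-(benzyloxy)phenyl]-4-oxo-3,4-dihydro-2H-pyran-6-yl}acetyl chloride | ClC(=O)CC1=CC(=O)C[C@H](c2ccc(OCc3ccccc3)cc2)O1
F3 | step 2 | (1R)-1-[4-(benzyloxy)phenyl]-3-methylbut-3-en-1-ol | CC(=C)C[C@@H](O)c1ccc(OCc2ccccc2)cc1
F4 | step 2 | {[(1R)-1-[4-(benzyloxy)phenyl]-3-methylbut-3-en-1-yl]oxy}(tert-butyl)dimethylsilane | CC(=C)C[C@@H](O[Si](C)(C)C(C)(C)C)c1ccc(OCc2ccccc2)cc1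
F5 | step 2 | (4R)-4-[4-(benzyloxy)phenyl]-4-[(tert-butyldimethylsilyl)oxy]butan-2-one | CC(=O)C[C@@H](O[Si](C)(C)C(C)(C)C)c1ccc(OCc2ccccc2)cc1
F6 | step 2 | methyl (5R)-5-[4-(benzyloxy)phenyl]-5-[(tert-butyldimethylsilyl)oxy]-2,4-dioxopentanoate | COC(=O)C(=O)CC(=O)C[C@@H](O[Si](C)(C)C(C)(C)C)c1ccc(OCc2ccccc2)cc1
F7 | step 6 | [2-(benzyloxy)phenyl]acetaldehyde | O=CCc1ccccc1OCc1ccccc1
F8 | step 6 | 1-(benzyloxy)-2-(prop-2-yn-1-yl)benzene | C#CCc1ccccc1OCc1ccccc1
F9 | step 6 | lithium 3-[2-(benzyloxy)phenyl]prop-1-yn-1-ide | [Li+].[C-]#CCc1ccccc1OCc1ccccc1
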